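**Retrosynthetic overview**

Ring A is the central caffeoyl ring, ring B the catechol of the enol ether unit, ring C the catechol of the danshensu unit.
- Last disconnections: global acidolysis of a fully protected precursor, and before it the propenoate C=C at ring A C1, made by Knoevenagel–Doebner condensation of a ring A aldehyde with the malonate half-ester of protected (R)-danshensu.
- Key disconnection: the bond from ring A C4 to the enol oxygen, made by nucleophilic aromatic substitution of the cesium enolate of a protected ring B arylpyruvate tert-butyl ester on 4-fluoro-3-(methoxymethoxy)benzaldehyde.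
- Feature the plan rests on: the ring A C4–O bond ends at the enol oxygen of 3,4-dihydroxyphenylpyruvic acid, and ring A C1, para to C4, carries a carbon that can be a formyl group (activating C4) before it becomes the propenoate.
- One protected (R)-danshensu tert-butyl ester serves twice: oxidised it gives the ring B pyruvate enol, acylated with Meldrum's acid it gives the ring C malonate.
- No ring of the target is formed: rings A, B and C are bought as benzene rings; only protecting benzodioxole rings (and one transient dioxolanone) are made and later opened.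

Key step: step 5

Assumption: (R)-danshensu is used as the free acid (the commercial sodium salt would be acidified and extracted first). The arylpyruvate ester is drawn as its Z enol, the tautomer expected to dominate; any keto tautomer present converges on the same enolate in step 5.

**Route**

Step 1
Reactants: 1 (R)-danshensu
Product: 3 (2R)-3-(2,2-dimethyl-1,3-benzodioxol-5-yl)-2-hydroxypropanoic acid, via dioxolanone bis-acetonide 2 (not isolated)
Conditions: Me2C(OMe)2 (excess), TsOH·H2O (cat.), PhH, reflux, Soxhlet (4 Å MS); then LiOH, THF/H2O, 0 °C; then 1 M HCl to pH 3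
Reagents that add atoms: 2,2-dimethoxypropane COC(C)(C)OC; lithium hydroxide [Li+].[OH-]
Why: Acid-catalysed transketalisation should turn the catechol into the 2,2-dimethyl-1,3-benzodioxole and the α-hydroxy acid into a 1,3-dioxolan-4-one, and mild hydroxide then opens only this activated lactone-type ketal, so the stereocentre, never deprotonated or ionised, stays R.

Step 2
Reactants: 3 (2R)-3-(2,2-dimethyl-1,3-benzodioxol-5-yl)-2-hydroxypropanoic acid
Product: 4 tert-butyl (2R)-3-(2,2-dimethyl-1,3-benzodioxol-5-yl)-2-hydroxypropanoate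
Conditions: Cl3CC(=NH)OtBu (2.5 equiv), CH2Cl2/cyclohexane, rt
Reagents that add atoms: tert-butyl 2,2,2-trichloroacetimidate CC(C)(C)OC(=N)C(Cl)(Cl)Cl
Why: Imidate esterification, in which the carboxylic acid itself protonates the imidate and is tert-butylated while the secondary alcohol would need a Lewis acid catalyst, so the hydroxyl stays free and the stereocentre is untouched.

Step 3
Reactants: 4 tert-butyl (2R)-3-(2,2-dimethyl-1,3-benzodioxol-5-yl)-2-hydroxypropanoate
Product: 6 tert-butyl (2Z)-3-(2,2-dimethyl-1,3-benzodioxol-5-yl)-2-hydroxyprop-2-enoate, via keto tautomer 5 (not isolated)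
Conditions: Dess–Martin periodinane (1.1 equiv), CH2Cl2, 0 °C to rt, under Ar
Reagents that add atoms: none
Why: Dess–Martin oxidation of the secondary α-hydroxy ester gives the α-keto ester, which should tautomerise to the enol conjugated with ring B and hydrogen-bonded to the ester carbonyl (ring B cis to the hydroxyl, Z); the stereocentre is removed on purpose, and a limited charge of oxidant at low temperature protects the electron-rich enol.

Step 4
Reactants: 7 4-fluoro-3-hydroxybenzaldehyde
Product: 8 4-fluoro-3-(methoxymethoxy)benzaldehyde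
Conditions: MOMCl, K2CO3, acetone, 0 °C to rt
Reagents that add atoms: chloromethyl methyl ether COCCl
Why: Williamson alkylation of the phenoxide masks the hydroxyl, which as a free phenoxide would deactivate the ring toward substitution and compete as a nucleophile in step 5.

Step 5
Reactants: 6 tert-butyl (2Z)-3-(2,2-dimethyl-1,3-benzodioxol-5-yl)-2-hydroxyprop-2-enoate; 8 4-fluoro-3-(methoxymethoxy)benzaldehyde
Product: 10 tert-butyl (2Z)-3-(2,2-dimethyl-1,3-benzodioxol-5-yl)-2-[4-formyl-2-(methoxymethoxy)phenoxy]prop-2-enoate, via cesium enolate 9 (not isolated)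
Conditions: Cs2CO3 (1.5 equiv), degassed DMSO, 4 Å MS, rt, 30 min, under Ar; then 8 (1.5 equiv), 70 °C
Reagents that add atoms: none
Why: Proposed new method: Cs2CO3 in DMSO turns enol 6 into the loosely paired cesium enolate 9, whose oxygen adds to C4 of 8 para to the formyl group to give a Meisenheimer adduct with the charge on the formyl oxygen, and loss of fluoride forms the ring A C4–O bond (addition–elimination nucleophilic aromatic substitution). The closest known reaction type is diaryl ether formation from phenoxides and 4-fluorobenzaldehydes under carbonate in dipolar aprotic solvents; the enolate oxygen of an α-keto ester, of basicity similar to a phenoxide, has not been used in this role. No ring closes and no stereocentre forms; the Z geometry is that of the enolate, in which ring B lies cis to oxygen and trans to the bulky ester, and it is also the more stable geometry of the product. Two selectivities are needed: oxygen over carbon arylation, which the hard fluoroarene, the free oxyanion and the loss of styrene conjugation at a crowded benzylic carbon on C-attack should secure, and attack at C4 over aldol addition to the formyl group. The second should hold because aldol addition of this stabilised enolate is reversible whereas fluoride loss is not, and because the tert-butyl ester, the fully pre-formed enolate and the absence of a proton source slow the lactonisation and dehydration that would make the aldol path irreversible.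

Step 6
Reactants: 4 tert-butyl (2R)-3-(2,2-dimethyl-1,3-benzodioxol-5-yl)-2-hydroxypropanoate
Product: 11 3-{[(2R)-1-tert-butoxy-3-(2,2-dimethyl-1,3-benzodioxol-5-yl)-1-oxopropan-2-yl]oxy}-3-oxopropanoic acid
Conditions: Meldrum's acid (1.2 equiv), PhMe, 95 °C
Reagents that add atoms: Meldrum's acid (2,2-dimethyl-1,3-dioxane-4,6-dione) CC1(C)OC(=O)CC(=O)O1
Why: Thermal ring opening of Meldrum's acid by the alcohol, with loss of acetone, acylates the hydroxyl and gives the malonic acid half-ester under neutral conditions that leave the tert-butyl ester, the acetonide and the stereocentre intact.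

Step 7
Reactants: 10 tert-butyl (2Z)-3-(2,2-dimethyl-1,3-benzodioxol-5-yl)-2-[4-formyl-2-(methoxymethoxy)phenoxy]prop-2-enoate; 11 3-{[(2R)-1-tert-butoxy-3-(2,2-dimethyl-1,3-benzodioxol-5-yl)-1-oxopropan-2-yl]oxy}-3-oxopropanoic acid
Product: 13 tert-butyl (2Z)-2-{4-[(1E)-3-{[(2R)-1-tert-butoxy-3-(2,2-dimethyl-1,3-benzodioxol-5-yl)-1-oxopropan-2-yl]oxy}-3-oxoprop-1-en-1-yl]-2-(methoxymethoxy)phenoxy}-3-(2,2-dimethyl-1,3-benzodioxol-5-yl)prop-2-enoate, via arylidenemalonate half-ester 12 (not isolated)
Conditions: 11 (1.5 equiv), pyridine, piperidine (0.2 equiv), 60 °C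
Reagents that add atoms: none
Why: Knoevenagel–Doebner condensation, in which the piperidine-activated aldehyde condenses with the malonate half-ester and the adduct loses CO2 in pyridine to give the E-cinnamate (the thermodynamic geometry of the decarboxylative elimination) under conditions too weakly basic to epimerise the α-acyloxy ester stereocentre.

Step 8
Reactants: 13 the fully protected ester from step 7
Product: 14 (2R)-2-{[(2E)-3-(4-{[(1Z)-1-carboxy-2-(3,4-dihydroxyphenyl)ethenyl]oxy}-3-hydroxyphenyl)prop-2-enoyl]oxy}-3-(3,4-dihydroxyphenyl)propanoic acid (CNP0157552.2)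
Conditions: TFA/H2O (9:1), 0 °C to rt, under Ar
Reagents that add atoms: none
Why: Acidolysis, in which trifluoroacetic acid cleaves both tert-butyl esters by alkyl–oxygen fission and, with the water present, hydrolyses the methoxymethyl ether and the two catechol acetonides, while the electron-poor α-aryloxyacrylic acid, the cinnamate ester and the stereocentre should not be affected by acid at room temperature.

**Compound list**

1 | (R)-danshensu, (2R)-3-(3,4-dihydroxyphenyl)-2-hydroxypropanoic acid | O[C@H](Cc1ccc(O)c(O)c1)C(=O)O | starting material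
2 | (5R)-5-[(2,2-dimethyl-1,3-benzodioxol-5-yl)methyl]-2,2-dimethyl-1,3-dioxolan-4-one (dioxolanone bis-acetonide, not isolated) | CC1(C)O[C@H](Cc2ccc3OC(C)(C)Oc3c2)C(=O)O1 | intermediate
3 | (2R)-3-(2,2-dimethyl-1,3-benzodioxol-5-yl)-2-hydroxypropanoic acid | O[C@H](Cc1ccc2OC(C)(C)Oc2c1)C(=O)O | intermediate
4 | tert-butyl (2R)-3-(2,2-dimethyl-1,3-benzodioxol-5-yl)-2-hydroxypropanoate | O[C@H](Cc1ccc2OC(C)(C)Oc2c1)C(=O)OC(C)(C)C | intermediate
5 | tert-butyl 3-(2,2-dimethyl-1,3-benzodioxol-5-yl)-2-oxopropanoate (keto tautomer, not isolated) | CC(C)(C)OC(=O)C(=O)Cc1ccc2OC(C)(C)Oc2c1 | intermediate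
6 | tert-butyl (2Z)-3-(2,2-dimethyl-1,3-benzodioxol-5-yl)-2-hydroxyprop-2-enoate | CC(C)(C)OC(=O)/C(O)=C/c1ccc2OC(C)(C)Oc2c1 | intermediate
7 | 4-fluoro-3-hydroxybenzaldehyde | O=Cc1ccc(F)c(O)c1 | starting material
8 | 4-fluoro-3-(methoxymethoxy)benzaldehyde | COCOc1cc(C=O)ccc1F | intermediate
9 | cesium (1Z)-1-(tert-butoxycarbonyl)-2-(2,2-dimethyl-1,3-benzodioxol-5-yl)ethenolate (cesium enolate of 6, not isolated) | CC(C)(C)OC(=O)/C([O-])=C/c1ccc2OC(C)(C)Oc2c1.[Cs+] | intermediate
10 | tert-butyl (2Z)-3-(2,2-dimethyl-1,3-benzodioxol-5-yl)-2-[4-formyl-2-(methoxymethoxy)phenoxy]prop-2-enoate | CC(C)(C)OC(=O)/C(=C/c1ccc2OC(C)(C)Oc2c1)Oc1ccc(C=O)cc1OCOC | intermediate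
11 | 3-{[(2R)-1-tert-butoxy-3-(2,2-dimethyl-1,3-benzodioxol-5-yl)-1-oxopropan-2-yl]oxy}-3-oxopropanoic acid | OC(=O)CC(=O)O[C@H](Cc1ccc2OC(C)(C)Oc2c1)C(=O)OC(C)(C)C | intermediate
12 | arylidenemalonate half-ester: 10 with its formyl carbon condensed onto the malonate CH2 of 11, new alkene geometry undefined (not isolated) | CC(C)(C)OC(=O)/C(=C/c1ccc2OC(C)(C)Oc2c1)Oc1ccc(C=C(C(=O)O)C(=O)O[C@H](Cc3ccc4OC(C)(C)Oc4c3)C(=O)OC(C)(C)C)cc1OCOC | intermediate
13 | tert-butyl (2Z)-2-{4-[(1E)-3-{[(2R)-1-tert-butoxy-3-(2,2-dimethyl-1,3-benzodioxol-5-yl)-1-oxopropan-2-yl]oxy}-3-oxoprop-1-en-1-yl]-2-(methoxymethoxy)phenoxy}-3-(2,2-dimethyl-1,3-benzodioxol-5-yl)prop-2-enoate | CC(C)(C)OC(=O)/C(=C/c1ccc2OC(C)(C)Oc2c1)Oc1ccc(/C=C/C(=O)O[C@H](Cc3ccc4OC(C)(C)Oc4c3)C(=O)OC(C)(C)C)cc1OCOC | intermediate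
14 | (2R)-2-{[(2E)-3-(4-{[(1Z)-1-carboxy-2-(3,4-dihydroxyphenyl)ethenyl]oxy}-3-hydroxyphenyl)prop-2-enoyl]oxy}-3-(3,4-dihydroxyphenyl)propanoic acid | O=C(/C=C/c1ccc(O/C(=C\c2ccc(O)c(O)c2)C(=O)O)c(O)c1)O[C@H](Cc1ccc(O)c(O)c1)C(=O)O | target

**Step count**

Total steps: 8. Longest linear sequence: 6 steps (steps 1, 2, 3, 5, 7, 8 from (R)-danshensu).

**Steps most likely to fail**

Step 5 (the key step). The enolate may add through carbon to the formyl group of 8 and then dehydrate or lactonise faster than its oxygen displaces fluoride from the only moderately activated, ortho-alkoxylated ring. C-arylation and oxidative cleavage of the enolate by traces of air are further drains. The fallback builds the enol ether by aldol condensation, sets out from 8 and returns at 10.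
- Fluoride of 8 would be displaced by the sodium alkoxide of tert-butyl glycolate (NaH, DMF, 0 °C to rt; alkoxide substitution para to a formyl group is a known reaction type) to give tert-butyl 2-[4-formyl-2-(methoxymethoxy)phenoxy]acetate F1.
- The formyl group would be masked (HC(OMe)3, MeOH, PPTS cat.) as tert-butyl 2-[4-(dimethoxymethyl)-2-(methoxymethoxy)phenoxy]acetate F2.
- Its lithium enolate (LiN(iPr)2, THF, −78 °C) would add to purchased 2,2-dimethyl-1,3-benzodioxole-5-carbaldehyde to give tert-butyl 2-[4-(dimethoxymethyl)-2-(methoxymethoxy)phenoxy]-3-(2,2-dimethyl-1,3-benzodioxol-5-yl)-3-hydroxypropanoate F3.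
- Mesylation (MsCl, Et3N, CH2Cl2, 0 °C) would give the corresponding mesylate F4, which DBU in the same flask should eliminate to tert-butyl (2Z)-2-[4-(dimethoxymethyl)-2-(methoxymethoxy)phenoxy]-3-(2,2-dimethyl-1,3-benzodioxol-5-yl)prop-2-enoate F5. This is the thermodynamic isomer; any E isomer would be separated or equilibrated with a trace of iodine.
- PPTS in wet acetone at rt would then free the aldehyde and give 10.

Step 8. The formaldehyde or methoxymethyl and tert-butyl cations set free may be captured by the three freshly unmasked catechol rings. The benzodioxole ketals may cleave incompletely, and acid may close the ring A hydroxyl onto the neighbouring acrylic acid. The fallback removes the formaldehyde source first, while all catechols are still ketals; it sets out from 13 and returns at 14. ZnBr2 and n-PrSH in CH2Cl2 at 0 °C (a known rapid cleavage of methoxymethyl ethers that traps the CH2 unit as a dithioacetal) would give the ring A phenol with both tert-butyl esters and both acetonides intact F6. TFA/H2O would then have to remove only tert-butyl and isopropylidene groups to reach 14.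

Step 1. The catechol of a poorly soluble free hydroxy acid may ketalise incompletely, the methanol set free may esterify the acid, and the catechol may oxidise in air at reflux. The fallback masks the carboxyl group first, sets out from 1 and returns at 3. Fischer esterification (MeOH, HCl generated from AcCl, rt) would give methyl (2R)-3-(3,4-dihydroxyphenyl)-2-hydroxypropanoate F7. The soluble ester would be ketalised (Me2C(OMe)2, TsOH·H2O cat., PhH, reflux, Soxhlet with 4 Å MS) to methyl (2R)-3-(2,2-dimethyl-1,3-benzodioxol-5-yl)-2-hydroxypropanoate F8. LiOH in THF/H2O at 0 °C would then give acid 3.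

Further compounds
F1 | step 5 | tert-butyl 2-[4-formyl-2-(methoxymethoxy)phenoxy]acetate | CC(C)(C)OC(=O)COc1ccc(C=O)cc1OCOC
F2 | step 5 | tert-butyl 2-[4-(dimethoxymethyl)-2-(methoxymethoxy)phenoxy]acetate | CC(C)(C)OC(=O)COc1ccc(C(OC)OC)cc1OCOC
F3 | step 5 | tert-butyl 2-[4-(dimethoxymethyl)-2-(methoxymethoxy)phenoxy]-3-(2,2-dimethyl-1,3-benzodioxol-5-yl)-3-hydroxypropanoate (diastereomer mixture) | CC(C)(C)OC(=O)C(Oc1ccc(C(OC)OC)cc1OCOC)C(O)c1ccc2OC(C)(C)Oc2c1
F4 | step 5 | tert-butyl 2-[4-(dimethoxymethyl)-2-(methoxymethoxy)phenoxy]-3-(2,2-dimethyl-1,3-benzodioxol-5-yl)-3-(methanesulfonyloxy)propanoate (not isolated) | CC(C)(C)OC(=O)C(Oc1ccc(C(OC)OC)cc1OCOC)C(OS(C)(=O)=O)c1ccc2OC(C)(C)Oc2c1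
F5 | step 5 | tert-butyl (2Z)-2-[4-(dimethoxymethyl)-2-(methoxymethoxy)phenoxy]-3-(2,2-dimethyl-1,3-benzodioxol-5-yl)prop-2-enoate | CC(C)(C)OC(=O)/C(=C/c1ccc2OC(C)(C)Oc2c1)Oc1ccc(C(OC)OC)cc1OCOC
F6 | step 8 | tert-butyl (2Z)-2-{4-[(1E)-3-{[(2R)-1-tert-butoxy-3-(2,2-dimethyl-1,3-benzodioxol-5-yl)-1-oxopropan-2-yl]oxy}-3-oxoprop-1-en-1-yl]-2-hydroxyphenoxy}-3-(2,2-dimethyl-1,3-benzodioxol-5-yl)prop-2-enoate | CC(C)(C)OC(=O)/C(=C/c1ccc2OC(C)(C)Oc2c1)Oc1ccc(/C=C/C(=O)O[C@H](Cc3ccc4OC(C)(C)Oc4c3)C(=O)OC(C)(C)C)cc1O
F7 | step 1 | methyl (2R)-3-(3,4-dihydroxyphenyl)-2-hydroxypropanoate | O[C@H](Cc1ccc(O)c(O)c1)C(=O)OC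
F8 | step 1 | methyl (2R)-3-(2,2-dimethyl-1,3-benzodioxol-5-yl)-2-hydroxypropanoate | O[C@H](Cc1ccc2OC(C)(C)Oc2c1)C(=O)OC
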